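Your quick number hangs on a ratio, a run's lead over its fade time. The lead h is the product made so far divided by the present rate. The fade time τ is the time in which the rate falls by a factor e. Suppose the fading runs on the clock, and that at any one moment the rate goes in step with the free catalyst charged. One percent more free catalyst then reaches the same product earlier by one percent of h, and there it meets a rate that has faded less, so the apparent order in free catalyst is

n = 1 + h/τ

the same everywhere: reagent 12.5 mM

| flask | substrate | free catalyst | remark |
|---|---|---|---|
| Friday's | 2.5 mM | 10 µM | run made earlier |
| Wednesday's | 3.8 mM | 10 µM | run made earlier |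
| Thursday's | 5 mM | 15 µM | run made earlier |
| flask | 5.0 mM | 10 µM |  |

| run | time / s | product / % | substrate / % |
|---|---|---|---|
| Friday's | 10.0 | 7.5 | 91.9 |
| Friday's | 15.0 | 11.6 | 88.0 |
| Friday's | 30.0 | 19.1 | 80.0 |
| Friday's | 60.0 | 37.5 | 62.9 |
| Friday's | 120 | 54.7 | 42.1 |
| Wednesday's | 10.0 | 4.4 | 93.7 |
| Wednesday's | 25.0 | 13.7 | 86.3 |
| Wednesday's | 50.0 | 25.3 | 74.4 |
| Wednesday's | 80.0 | 34.0 | 65.7 |
| Wednesday's | 120 | 44.2 | 55.4 |
| Thursday's | 10.0 | 7.1 | 91.4 |
| Thursday's | 25.0 | 15.9 | 80.7 |
| Thursday's | 50.0 | 30.0 | 69.6 |
| Thursday's | 80.0 | 42.5 | 57.8 |
| Thursday's | 120 | 53.5 | 47.9 |

(readings scatter by 1 percentage point)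

- apparent order in reagent when 50% of the substrate are converted (percent change of the rate of making product for one percent more reagent charged)
- apparent order in free catalyst when 50% of the substrate are converted (percent change of the rate of making product for one percent more free catalyst charged)

- no earlier run changes the charge of reagent; that part of a forecast is a guess

Thursday's run crosses half conversion between its last two readings, and over its last two stretches we read product rates of 0.0208 mM/s and then 0.0138 mM/s, with the stretch midpoints 35.0 s apart. For Thursday's run this gives

τ = 84.2 s

h = 175 s

n = 3.07, give or take 0.854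

Now we go round once for the flask, which holds 66.7% of Thursday's catalyst. Its rate at half conversion comes to about 0.00396 mM/s, so its lead is 632 s and n is 8.50. That carries τ beyond the readings it was taken from, so we give this figure little weight and commit to the lower part of the span between 3.07 and 8.50.

Your forecast says 2.5 (1 to 6), lower than our Thursday figure, on the ground that “More catalyst then arrives sooner with more survivors”. For reagent, which no earlier run varies, we have no reckoning and leave your guess of 1.3 (0.2 to 3.5) standing.

The flask gives 1.1 in reagent and 3.5 in free catalyst.

    substrate + catalyst intermediate A ⇌ catalyst intermediate B (K = 58.8 /M, k = 2.83 × 10⁵ /M/s)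
    reagent + free catalyst → catalyst intermediate A (k = 650 /M/s)
    2 reagent → homo dimer (k = 1.40 /M/s)
    catalyst intermediate C → free catalyst + product (k = 26.1 /s)
    catalyst intermediate B → by-product + catalyst intermediate C (k = 24.4 /s)

In the flask, the first half-life of reagent at its charge by the step to homo dimer alone, 28.6 s, is shorter than the fade time 84.2 s we read on Thursday's run, and half conversion comes after 3.76 min, which is 2.68 of those fade times. At 3.00 min the flask has 8.29% of its reagent charge left while 54.3% of its substrate still stands.

The runs were computed from invented constants; noise was put on by code.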